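The target is a head-to-tail [2+2] homodimer of one styrylpyrone: its cyclobutane (C1, C6, C7 and C8 of the 2-oxabicyclo[4.2.0]octenone) joins the ring C5=C6 bond (pyrone numbering) of one 6-(4-hydroxystyryl)-4-methoxy-2-pyrone to the styryl C=C of a second. Everything rests on a biomimetic, topochemical photocycloaddition that forms C6–C7 and, closing the four-membered ring, the bond between the oxygen-bearing quaternary C1 and the pyronyl-bearing C8, setting all four stereocentres in one operation. The precursor is the monomer itself with a camphanoyl group on the phenol: the homochiral crystal should present a single pyrone face, and the two cyclobutane antipodes become separable diastereomers.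

Key step: step 3

Assumption: which cyclobutane antipode a given camphanoyl lattice favours cannot be predicted; the enantiomer of camphanic chloride that delivers the one shown is fixed in a first trial (the camphanoyl groups of known configuration allow the absolute configuration of 7 to be assigned by X-ray diffraction), and the route is written for it.

Step 1
Reactants: 1 4-methoxy-6-methyl-2H-pyran-2-one; 2 4-(tetrahydro-2H-pyran-2-yloxy)benzaldehyde
Product: 4 6-[(E)-2-(4-hydroxyphenyl)ethenyl]-4-methoxy-2H-pyran-2-one, via tetrahydropyranyl ether 3 (not isolated)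
Conditions: Mg(OMe)2, MeOH, reflux; then HCl in MeOH, rt
Reagents that add atoms: none
Why: Mg(OMe)2-mediated vinylogous aldol (Knoevenagel-type) condensation of the acidic 6-methyl group with the aldehyde, the standard entry to 6-styryl-4-methoxy-2-pyrones, should give the conjugated E-alkene under thermodynamic control, and the base-stable tetrahydropyranyl acetal is then cleaved by acid-catalysed acetal exchange.

Step 2
Reactants: 4 6-[(E)-2-(4-hydroxyphenyl)ethenyl]-4-methoxy-2H-pyran-2-one; 5 camphanic chloride of the handedness required for step 3
Product: 6 4-[(E)-2-(4-methoxy-2-oxo-2H-pyran-6-yl)ethenyl]phenyl camphanate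
Conditions: Et3N, DMAP (cat.), CH2Cl2/THF, 0 °C to rt
Reagents that add atoms: camphanic chloride 5, ClC(=O)C12CCC(C)(C(=O)O1)C2(C)C
Why: DMAP-catalysed O-acylation of the phenol by the acid chloride (nucleophilic acyl substitution); the bridgehead acyl group has no α-hydrogen, so the auxiliary cannot epimerise, and camphanates usually crystallise well.

Step 3
Reactants: 6 4-[(E)-2-(4-methoxy-2-oxo-2H-pyran-6-yl)ethenyl]phenyl camphanate (two molecules)
Product: 7 bis-camphanate of the (1R,6S,7S,8S)-dimer 8
Conditions: crystalline 6 (recrystallised from EtOAc/heptane), thin layer between Pyrex plates, 365 nm LED, 20 °C, periodic regrinding; then SiO2 chromatography and recrystallisation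
Reagents that add atoms: none
Why: Excitation of the styrylpyrone chromophore inside an antiparallel, offset π-stack should give a photochemical [2+2] cycloaddition between the ring C5=C6 bond of one molecule and the styryl C=C of its neighbour, in which the bond from pyrone C5 to the aryl-bearing carbon (C6–C7 of 7) is joined by the ring-closing bond from the oxygen-bearing pyrone C6 to the pyronyl-bearing carbon (C1–C8 of 7). The closest known reaction type is the topochemical head-to-tail photodimerisation of 6-styryl-2-pyrones and cinnamates in the crystal (parallel double bonds within about 4.2 Å), combined with the chiral-handle approach to asymmetric solid-state photodimerisation. The cyclobutane is closed by an intermolecular suprafacial–suprafacial [2+2] addition, which fuses it cis to the existing pyranone ring. C1 and C6 follow from cis addition to the ring alkene, the trans C7/C8 relationship from the E geometry held by the lattice, and the aryl-cis-to-pyranone, pyronyl-cis-to-styryl relationship from the stack in which the aryl ring of the upper molecule lies over the pyrone ring of the lower. Absolute configuration is controlled by the camphanoyl groups: a homochiral lattice has no inversion centres, so all reacting pairs are related by rotation or screw axes and expose the same pyrone face, and any minor cyclobutane antipode is a diastereomer that chromatography or crystallisation removes. The step needs cross-pairing of C5=C6 with the styryl bond in head-to-tail orientation and not styryl-to-styryl dimerisation, which the donor–acceptor stacking of the electron-rich aryl ester over the electron-poor methoxypyrone should secure.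

Step 4
Reactants: 7 bis-camphanate of the (1R,6S,7S,8S)-dimer
Product: 8 (1R,6S,7S,8S)-7-(4-hydroxyphenyl)-1-[(E)-2-(4-hydroxyphenyl)ethenyl]-5-methoxy-8-(4-methoxy-2-oxo-2H-pyran-6-yl)-2-oxabicyclo[4.2.0]oct-4-en-3-one
Conditions: K2CO3 (cat.), MeOH/THF, 0 °C; pH 7 buffer work-up
Reagents that add atoms: none
Why: Base-catalysed transesterification, in which the aryl esters are far more electrophilic than the vinylogous-carbonate lactone and the 4-methoxypyrone (which already tolerates methoxide in step 1); no stereocentre is involved, and even a reversible ionisation of the C1–O2 bond could reclose only to the cis-fused lactone.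

Compound list
1 | 4-methoxy-6-methyl-2H-pyran-2-one | Cc1cc(OC)cc(=O)o1 | starting material
2 | 4-(tetrahydro-2H-pyran-2-yloxy)benzaldehyde (racemic acetal) | O=Cc1ccc(OC2CCCCO2)cc1 | starting material
3 | 4-methoxy-6-{(E)-2-[4-(tetrahydro-2H-pyran-2-yloxy)phenyl]ethenyl}-2H-pyran-2-one (not isolated) | COc1cc(=O)oc(/C=C/c2ccc(OC3CCCCO3)cc2)c1 | intermediate
4 | 6-[(E)-2-(4-hydroxyphenyl)ethenyl]-4-methoxy-2H-pyran-2-one | COc1cc(=O)oc(/C=C/c2ccc(O)cc2)c1 | intermediate
5 | camphanic chloride, 4,7,7-trimethyl-3-oxo-2-oxabicyclo[2.2.1]heptane-1-carbonyl chloride (enantiopure; the SMILES of 5–7 omit the stereocentres of the camphanoyl groups) | ClC(=O)C12CCC(C)(C(=O)O1)C2(C)C | starting material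
6 | 4-[(E)-2-(4-methoxy-2-oxo-2H-pyran-6-yl)ethenyl]phenyl 4,7,7-trimethyl-3-oxo-2-oxabicyclo[2.2.1]heptane-1-carboxylate | COc1cc(=O)oc(/C=C/c2ccc(OC(=O)C34CCC(C)(C(=O)O3)C4(C)C)cc2)c1 | intermediate
7 | bis-camphanate of 8 on both phenols; core (1R,6S,7S,8S), cis-fused, C7 aryl cis to the pyranone carbon on C6, C8 pyronyl trans to the C7 aryl and cis to the C1 styryl | COC1=CC(=O)O[C@]2(/C=C/c3ccc(OC(=O)C45CCC(C)(C(=O)O4)C5(C)C)cc3)[C@H]1[C@H](c1ccc(OC(=O)C34CCC(C)(C(=O)O3)C4(C)C)cc1)[C@H]2c1cc(OC)cc(=O)o1 | intermediate
8 | (1R,6S,7S,8S)-7-(4-hydroxyphenyl)-1-[(E)-2-(4-hydroxyphenyl)ethenyl]-5-methoxy-8-(4-methoxy-2-oxo-2H-pyran-6-yl)-2-oxabicyclo[4.2.0]oct-4-en-3-one | COC1=CC(=O)O[C@]2(/C=C/c3ccc(O)cc3)[C@H]1[C@H](c1ccc(O)cc1)[C@H]2c1cc(OC)cc(=O)o1 | target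

Total step count: 4. Longest linear sequence: 4 steps (1 → 4 → 6 → 7 → 8).

Steps most likely to fail

Step 3 (key step). What may go wrong: the camphanate may crystallise so that neighbouring molecules are not stacked antiparallel with the ring C5=C6 bond of one parallel to, and within about 4 Å of, the styryl bond of the next. The lattice would then stay inert, dimerise styryl-to-styryl, or react through more than one contact with loss of facial control. Fallback, from 4 to F5: the free phenol 4, the presumed natural monomer, is itself irradiated as a crystalline powder (365 nm), where centrosymmetric antiparallel stacking is available, to give the racemic dimer F1. F1 is acylated on both phenols with (1S)-(−)-camphanic chloride F4 (Et3N, DMAP, CH2Cl2) to give F5 and the diastereomeric bis-camphanate F2. The two are separated by chromatography and crystallisation (classical resolution), and the route continues with F5 in place of 7.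

Step 4. What may go wrong: under basic methanolysis the liberated phenoxide of the styryl unit may expel the allylic lactone oxygen at C1 (vinylogous quinone-methide formation followed by fragmentation of the cyclobutane). Alternatively, methoxide may open a lactone ring as fast as it cleaves the hindered camphanate. Fallback, from 4 to 8: the covalent handle and its removal are dispensed with. Compound 4 is co-crystallised with the optically active diol host trans-2,2-dimethyl-α,α,α′,α′-tetraphenyl-1,3-dioxolane-4,5-dimethanol (the enantiomer that delivers 8); inclusion crystals of this host class with 2-pyranone guests such as coumarin are known to photodimerise enantioselectively. The inclusion crystal is irradiated at 365 nm and the host is removed by chromatography, which should give 8 directly with free phenols. Any remaining antipode is removed on a chiral stationary phase, and one calibration run settles the choice of host enantiomer. No new covalent compound is made.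

Step 1. What may go wrong: the electron-rich aldehyde may condense sluggishly while methoxide slowly opens the pyrone ring, so that conversion stalls. Fallback, from 1 back to 4: 1 is deprotonated at the 6-methyl group with LiN(i-Pr)2 (THF, −78 °C) and added to 2 to give the aldol adduct F3. Warming F3 with catalytic p-TsOH·H2O in toluene dehydrates the p-alkoxybenzylic alcohol (E1) to the E-styrylpyrone and hydrolyses the acetal with the water released, giving 4.

Further compounds
F1 | step 3 | racemic dimer: 8 together with its (1S,6R,7R,8R)-enantiomer | COC1=CC(=O)O[C@]2(/C=C/c3ccc(O)cc3)[C@H]1[C@H](c1ccc(O)cc1)[C@H]2c1cc(OC)cc(=O)o1.COC1=CC(=O)O[C@@]2(/C=C/c3ccc(O)cc3)[C@@H]1[C@@H](c1ccc(O)cc1)[C@@H]2c1cc(OC)cc(=O)o1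
F2 | step 3 | diastereomer of F5: bis[(1S,4R)-camphanate] of the (1S,6R,7R,8R)-dimer | COC1=CC(=O)O[C@@]2(/C=C/c3ccc(OC(=O)[C@@]45CC[C@@](C)(C(=O)O4)C5(C)C)cc3)[C@@H]1[C@@H](c1ccc(OC(=O)[C@@]34CC[C@@](C)(C(=O)O3)C4(C)C)cc1)[C@@H]2c1cc(OC)cc(=O)o1
F0 | step 4 | none | none
F3 | step 1 | 6-{2-hydroxy-2-[4-(tetrahydro-2H-pyran-2-yloxy)phenyl]ethyl}-4-methoxy-2H-pyran-2-one (mixture of stereoisomers) | COc1cc(=O)oc(CC(O)c2ccc(OC3CCCCO3)cc2)c1
F4 | step 3 | (1S)-(−)-camphanic chloride, (1S,4R)-4,7,7-trimethyl-3-oxo-2-oxabicyclo[2.2.1]heptane-1-carbonyl chloride (resolving agent) | ClC(=O)[C@@]12CC[C@@](C)(C(=O)O1)C2(C)C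
F5 | step 3 | bis[(1S,4R)-camphanate] of the (1R,6S,7S,8S)-dimer 8, from F1 and F4 | COC1=CC(=O)O[C@]2(/C=C/c3ccc(OC(=O)[C@@]45CC[C@@](C)(C(=O)O4)C5(C)C)cc3)[C@H]1[C@H](c1ccc(OC(=O)[C@@]34CC[C@@](C)(C(=O)O3)C4(C)C)cc1)[C@H]2c1cc(OC)cc(=O)o1
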